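**Strategy**

The route rests on cutting the side chain at C12′–C13′ (numbered outward from chromene C2): the bond between the methyl-bearing sp² carbon of the C11′=C12′ alkene and the adjoining allylic CH2. The key step, a Zweifel olefination, exploits this trisubstituted alkene: a C26 homoallylic pinacol boronate (from geranylgeraniol) and the (11′Z)-alkenyllithium of a chromene-bearing 2-iodoalkene are tied through boron as an ate complex, and iodine then triggers 1,2-migration and anti-elimination. One flask thus joins two nucleophilic carbons and inverts the Z-iodide into the required E-alkene. The (2R)-2H-chromene half comes from natural (R)-γ-tocotrienol, dehydrogenated at C3–C4 of the pyran ring and shortened at its terminal alkene.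

Key step: step 12

Remark: natural (2R,3′E,7′E)-γ-tocotrienol and (2E,6E,10E)-geranylgeraniol are taken as purchasable single isomers, and from compound 12 onward all work is done with exclusion of UV light, since 2H-chromenes can racemise by photochemical ring opening.

**Route**

Step 1
Reactants: 1 (2E,6E,10E)-geranylgeraniol
Product: 2 (2E,6E,10E)-geranylgeranyl bromide
Conditions: PBr3 (0.4 equiv), Et2O, −10 → 0 °C; used crude
Reagents that add atoms: phosphorus tribromide BrP(Br)Br
Why: Bromination of the primary allylic alcohol with PBr3 at low temperature is an SN2-type substitution without allylic transposition, so the 2E geometry is kept.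

Step 2
Reactants: 2 (2E,6E,10E)-geranylgeranyl bromide
Product: 3 (5E,9E,13E)-6,10,14,18-tetramethylnonadeca-5,9,13,17-tetraen-1-yne
Conditions: propyne, n-BuLi (2 equiv), TMEDA, Et2O–hexane, −78 → 0 °C (1,3-dilithiopropyne); then 2, −78 °C → rt; aq. NH4Cl
Reagents that add atoms: propyne CC#C
Why: Propargylation of an allylic bromide with 1,3-dilithiopropyne: the sp³ carbanion end is alkylated by SN2 at the primary allylic carbon and the acetylide end is protonated on work-up, which gives the terminal 1,5-enyne.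

Step 3
Reactants: 3 (5E,9E,13E)-6,10,14,18-tetramethylnonadeca-5,9,13,17-tetraen-1-yne
Product: 6 (3E,7E,11E,15E)-4,8,12,16,20-pentamethylhenicosa-3,7,11,15,19-pentaen-1-ol, via alkenyldimethylalane 4 (not isolated), via lithium alkenylalanate 5 (not isolated)
Conditions: Me3Al (2.5 equiv), Cp2ZrCl2 (0.25 equiv), CH2Cl2, 0 °C → rt; volatiles removed; n-BuLi (1 equiv), THF–hexane, −78 → 0 °C; oxirane (excess), 0 °C → rt; aq. work-up
Reagents that add atoms: trimethylaluminium C[Al](C)C; oxirane C1CO1
Why: Negishi zirconium-catalysed carboalumination adds methyl and aluminium syn across the terminal alkyne with methyl on the internal carbon, which fixes the new E-trisubstituted alkene, and the derived alanate opens oxirane with retention of the alkene geometry to give the homoallylic alcohol.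

Step 4
Reactants: 6 (3E,7E,11E,15E)-4,8,12,16,20-pentamethylhenicosa-3,7,11,15,19-pentaen-1-ol
Product: 7 (3E,7E,11E,15E)-1-iodo-4,8,12,16,20-pentamethylhenicosa-3,7,11,15,19-pentaene
Conditions: I2, PPh3, imidazole, CH2Cl2, 0 °C → rt
Reagents that add atoms: iodine II
Why: Appel-type iodination of a primary alcohol (SN2 on the alkoxyphosphonium ion) should leave the trisubstituted alkenes untouched.

Step 5
Reactants: 7 (3E,7E,11E,15E)-1-iodo-4,8,12,16,20-pentamethylhenicosa-3,7,11,15,19-pentaene
Product: 9 2-[(3E,7E,11E,15E)-4,8,12,16,20-pentamethylhenicosa-3,7,11,15,19-pentaen-1-yl]-4,4,5,5-tetramethyl-1,3,2-dioxaborolane, via homoallyllithium 8 (not isolated)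
Conditions: t-BuLi (2.1 equiv), Et2O–pentane, −78 °C; then i-PrOBpin, −78 °C → rt; aq. NH4Cl
Reagents that add atoms: 2-isopropoxy-4,4,5,5-tetramethyl-1,3,2-dioxaborolane CC(C)OB1OC(C)(C)C(C)(C)O1
Why: Iodine–lithium exchange with two equivalents of t-BuLi gives the primary alkyllithium, which is borylated by addition to i-PrOBpin and loss of isopropoxide.

Step 6
Reactants: 10 (R)-γ-tocotrienol
Product: 11 O-triisopropylsilyl-(R)-γ-tocotrienol
Conditions: TIPSOTf (1.3 equiv), 2,6-lutidine (2 equiv), CH2Cl2, 0 °C → rt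
Reagents that add atoms: triisopropylsilyl triflate CC(C)[Si](C(C)C)(C(C)C)OS(=O)(=O)C(F)(F)F
Why: Silylation of the phenol gives a bulky aryl silyl ether that should withstand DDQ, t-BuLi and brief methoxide treatment later and is removed by fluoride at the end.

Step 7
Reactants: 11 O-triisopropylsilyl-(R)-γ-tocotrienol
Product: 12 O-triisopropylsilyl-(R)-3,4-dehydro-γ-tocotrienol
Conditions: DDQ (1.5 equiv), dry benzene, reflux, Ar, dark
Reagents that add atoms: none
Why: DDQ dehydrogenation of a chroman to a 2H-chromene proceeds by hydride abstraction from benzylic C4 (cation stabilised by the ortho ring oxygen O1) and loss of a proton from C3, and since the C2–O1 bond is not touched the (R) centre of the chiral pool is retained.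

Step 8
Reactants: 12 O-triisopropylsilyl-(R)-3,4-dehydro-γ-tocotrienol
Product: 13 (2E,6E,10E)-2,6,10-trimethyl-13-[(2R)-2,7,8-trimethyl-6-(triisopropylsilyloxy)-2H-chromen-2-yl]trideca-2,6,10-trien-1-ol
Conditions: SeO2 (0.3 equiv), t-BuOOH (2 equiv), salicylic acid (0.1 equiv), CH2Cl2, 0 °C → rt; stopped at partial conversion, 12 recycled
Reagents that add atoms: selenium dioxide O=[Se]=O (oxygen-transfer catalyst); tert-butyl hydroperoxide CC(C)(C)OO (stoichiometric oxygen source)
Why: SeO2/t-BuOOH allylic oxidation (ene reaction, then [2,3]-sigmatropic shift) is known to hydroxylate the E-methyl group of the terminal isopropylidene unit of polyprenyl chains in preference to internal positions, and the chromene alkene has no allylic hydrogen.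

Step 9
Reactants: 13 the terminal E-allylic alcohol
Product: 14 [3-{(3E,7E)-3,7-dimethyl-10-[(2R)-2,7,8-trimethyl-6-(triisopropylsilyloxy)-2H-chromen-2-yl]deca-3,7-dien-1-yl}-2-methyloxiran-2-yl]methanol
Conditions: VO(acac)2 (3 mol %), t-BuOOH (1.3 equiv), CH2Cl2, 0 °C → rt
Reagents that add atoms: tert-butyl hydroperoxide CC(C)(C)OO
Why: Hydroxyl-directed vanadium-catalysed epoxidation oxidises only the alkene of the allylic alcohol; the two epoxide centres form without control, which does not matter because both carbons are cleaved in the next step.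

Step 10
Reactants: 14 the 2,3-epoxy alcohol
Product: 15 (4E,8E)-4,8-dimethyl-11-[(2R)-2,7,8-trimethyl-6-(triisopropylsilyloxy)-2H-chromen-2-yl]undeca-4,8-dienal
Conditions: H5IO6 (2.2 equiv), THF–H2O, 0 °C, short reaction time
Reagents that add atoms: none
Why: Periodic acid hydrolyses the epoxy alcohol to the 1,2,3-triol and cleaves both glycol C–C bonds (Malaprade cleavage), which leaves C11′ as the aldehyde.

Step 11
Reactants: 15 the chromene aldehyde
Product: 16 triisopropyl{[(2R)-2-[(3E,7E,11Z)-12-iodo-4,8-dimethyltrideca-3,7,11-trien-1-yl]-2,7,8-trimethyl-2H-chromen-6-yl]oxy}silane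
Conditions: EtPPh3I, n-BuLi, THF, rt; I2, −78 °C; NaHMDS, −78 → −20 °C; then 15, −78 → −20 °C
Reagents that add atoms: ethyltriphenylphosphonium iodide CC[P+](c1ccccc1)(c1ccccc1)c1ccccc1.[I-]; iodine II
Why: Stork–Zhao-type Wittig olefination with the α-iodoethylidene ylide should give the (Z)-2-iodo-2-alkene (iodine cis to the chain) under kinetic control at low temperature.

Step 12
Reactants: 9 the C26 homoallylic pinacol boronate; 16 the (11′Z)-iodoalkene
Product: 20 O-triisopropylsilyl-plastochromenol-8, via alkenyllithium 17 (not isolated), via lithium boronate complex 18 (not isolated), via β-iodo boronic ester 19 (not isolated)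
Conditions: 16, t-BuLi (2.0 equiv), Et2O, −78 °C; then 9 (1.1 equiv) in THF, −78 °C; I2 (1.1 equiv) in MeOH, −78 °C; NaOMe (3 equiv) in MeOH, −78 °C → rt; aq. Na2S2O3; dark
Reagents that add atoms: none
Why: This is a Zweifel olefination in its boronic-ester form: iodine–lithium exchange on 16 occurs with retention to give (Z)-alkenyllithium 17, which adds to the boron of 9 to give ate complex 18, so that the two nucleophilic carbons C12′ and C13′ sit on one boron atom. Iodine attacks the electron-rich alkenyl–boron π bond of 18, and the iodonium ion is opened by 1,2-migration of the primary C13′ alkyl group from boron to C12′ anti to iodine; this forms the C12′–C13′ bond and gives β-iodo boronic ester 19, from which methoxide induces anti elimination of boron and iodide. The closest known reaction type is the iodine-induced coupling of alkenyllithiums with alkyl pinacol boronates to trisubstituted alkenes; no ring is closed and no stereocentre is created. The double-bond geometry is controlled by the substrate, because anti migration followed by anti elimination replaces boron by carbon with inversion, so the 11′Z iodide (iodine cis to C10′) should deliver the 11′E alkene with the methyl group cis to C10′. The step needs iodine to select one of nine C=C bonds, which the anionic boronate (far more nucleophilic than the neutral trisubstituted alkenes and the chromene alkene) together with 1.1 equiv of I2 at −78 °C should secure, and it needs the right group to migrate, which is secured because the alkyl chain is the only carbon ligand on boron besides the alkenyl group; the aryl TIPS ether should survive the brief methoxide treatment and the (R) centre at C2 is not involved.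

Step 13
Reactants: 20 O-triisopropylsilyl-plastochromenol-8
Product: 21 plastochromenol-8
Conditions: TBAF (1.2 equiv), degassed THF, 0 °C; aq. NH4Cl; Ar, dark
Reagents that add atoms: none
Why: Fluoride cleavage of the aryl silyl ether should liberate the phenol without touching the polyene, the chromene or the C2 centre.

**Compound list**

1 | (2E,6E,10E)-geranylgeraniol, (2E,6E,10E)-3,7,11,15-tetramethylhexadeca-2,6,10,14-tetraen-1-ol | CC(C)=CCC/C(C)=C/CC/C(C)=C/CC/C(C)=C/CO | starting material
2 | (2E,6E,10E)-geranylgeranyl bromide | CC(C)=CCC/C(C)=C/CC/C(C)=C/CC/C(C)=C/CBr | intermediate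
3 | (5E,9E,13E)-6,10,14,18-tetramethylnonadeca-5,9,13,17-tetraen-1-yne | CC(C)=CCC/C(C)=C/CC/C(C)=C/CC/C(C)=C/CCC#C | intermediate
4 | dimethyl[(1E,5E,9E,13E)-2,6,10,14,18-pentamethylnonadeca-1,5,9,13,17-pentaen-1-yl]alane (not isolated) | CC(C)=CCC/C(C)=C/CC/C(C)=C/CC/C(C)=C/CC/C(C)=C/[Al](C)C | intermediate
5 | lithium butyl(dimethyl)alkenylalanate derived from 4 (not isolated) | [Li+].CC(C)=CCC/C(C)=C/CC/C(C)=C/CC/C(C)=C/CC/C(C)=C/[Al-](C)(C)CCCC | intermediate
6 | (3E,7E,11E,15E)-4,8,12,16,20-pentamethylhenicosa-3,7,11,15,19-pentaen-1-ol | CC(C)=CCC/C(C)=C/CC/C(C)=C/CC/C(C)=C/CC/C(C)=C/CCO | intermediate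
7 | (3E,7E,11E,15E)-1-iodo-4,8,12,16,20-pentamethylhenicosa-3,7,11,15,19-pentaene | CC(C)=CCC/C(C)=C/CC/C(C)=C/CC/C(C)=C/CC/C(C)=C/CCI | intermediate
8 | primary homoallyllithium derived from 7 (not isolated) | CC(C)=CCC/C(C)=C/CC/C(C)=C/CC/C(C)=C/CC/C(C)=C/CC[Li] | intermediate
9 | 2-[(3E,7E,11E,15E)-4,8,12,16,20-pentamethylhenicosa-3,7,11,15,19-pentaen-1-yl]-4,4,5,5-tetramethyl-1,3,2-dioxaborolane | CC(C)=CCC/C(C)=C/CC/C(C)=C/CC/C(C)=C/CC/C(C)=C/CCB1OC(C)(C)C(C)(C)O1 | intermediate
10 | (R)-γ-tocotrienol, (2R)-2,7,8-trimethyl-2-[(3E,7E)-4,8,12-trimethyltrideca-3,7,11-trien-1-yl]chroman-6-ol | CC(C)=CCC/C(C)=C/CC/C(C)=C/CC[C@]1(C)CCc2cc(O)c(C)c(C)c2O1 | starting material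
11 | O-triisopropylsilyl-(R)-γ-tocotrienol | CC(C)=CCC/C(C)=C/CC/C(C)=C/CC[C@]1(C)CCc2cc(O[Si](C(C)C)(C(C)C)C(C)C)c(C)c(C)c2O1 | intermediate
12 | O-triisopropylsilyl-(R)-3,4-dehydro-γ-tocotrienol, the (2R)-2H-chromene | CC(C)=CCC/C(C)=C/CC/C(C)=C/CC[C@]1(C)C=Cc2cc(O[Si](C(C)C)(C(C)C)C(C)C)c(C)c(C)c2O1 | intermediate
13 | (2E,6E,10E)-2,6,10-trimethyl-13-[(2R)-2,7,8-trimethyl-6-(triisopropylsilyloxy)-2H-chromen-2-yl]trideca-2,6,10-trien-1-ol | OC/C(C)=C/CC/C(C)=C/CC/C(C)=C/CC[C@]1(C)C=Cc2cc(O[Si](C(C)C)(C(C)C)C(C)C)c(C)c(C)c2O1 | intermediate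
14 | terminal trans-2,3-epoxy alcohol of 13, both epoxide diastereomers | OCC1(C)OC1CC/C(C)=C/CC/C(C)=C/CC[C@]2(C)C=Cc3cc(O[Si](C(C)C)(C(C)C)C(C)C)c(C)c(C)c3O2 | intermediate
15 | (4E,8E)-4,8-dimethyl-11-[(2R)-2,7,8-trimethyl-6-(triisopropylsilyloxy)-2H-chromen-2-yl]undeca-4,8-dienal | O=CCC/C(C)=C/CC/C(C)=C/CC[C@]1(C)C=Cc2cc(O[Si](C(C)C)(C(C)C)C(C)C)c(C)c(C)c2O1 | intermediate
16 | (11′Z)-iodoalkene, triisopropyl{[(2R)-2-[(3E,7E,11Z)-12-iodo-4,8-dimethyltrideca-3,7,11-trien-1-yl]-2,7,8-trimethyl-2H-chromen-6-yl]oxy}silane | C/C(I)=C/CC/C(C)=C/CC/C(C)=C/CC[C@]1(C)C=Cc2cc(O[Si](C(C)C)(C(C)C)C(C)C)c(C)c(C)c2O1 | intermediate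
17 | (Z)-alkenyllithium from 16, lithium cis to C10′ (not isolated) | [Li]/C(C)=C\CC/C(C)=C/CC/C(C)=C/CC[C@]1(C)C=Cc2cc(O[Si](C(C)C)(C(C)C)C(C)C)c(C)c(C)c2O1 | intermediate
18 | lithium alkyl(alkenyl)pinacolatoborate from 9 and 17, boron cis to C10′ (not isolated) | [Li+].CC(C)=CCC/C(C)=C/CC/C(C)=C/CC/C(C)=C/CC/C(C)=C/CC[B-]1(OC(C)(C)C(C)(C)O1)/C(C)=C\CC/C(C)=C/CC/C(C)=C/CC[C@]2(C)C=Cc3cc(O[Si](C(C)C)(C(C)C)C(C)C)c(C)c(C)c3O2 | intermediate
19 | β-iodo boronic ester, Bpin and CH3 on C12′, iodine on C11′ (not isolated) | CC(C)=CCC/C(C)=C/CC/C(C)=C/CC/C(C)=C/CC/C(C)=C/CCC(C)(B1OC(C)(C)C(C)(C)O1)C(I)CC/C(C)=C/CC/C(C)=C/CC[C@]2(C)C=Cc3cc(O[Si](C(C)C)(C(C)C)C(C)C)c(C)c(C)c3O2 | intermediate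
20 | O-triisopropylsilyl-plastochromenol-8 | CC(C)=CCC/C(C)=C/CC/C(C)=C/CC/C(C)=C/CC/C(C)=C/CC/C(C)=C/CC/C(C)=C/CC/C(C)=C/CC[C@]1(C)C=Cc2cc(O[Si](C(C)C)(C(C)C)C(C)C)c(C)c(C)c2O1 | intermediate
21 | plastochromenol-8, (2R)-2,7,8-trimethyl-2-[all-E-octaprenylmethyl side chain]-2H-chromen-6-ol | CC(C)=CCC/C(C)=C/CC/C(C)=C/CC/C(C)=C/CC/C(C)=C/CC/C(C)=C/CC/C(C)=C/CC/C(C)=C/CC[C@]1(C)C=Cc2cc(O)c(C)c(C)c2O1 | target

**Step count and risks**

Total step count: 13 (steps 1–5 for the boronate, steps 6–11 for the iodoalkene, steps 12–13 for union and deprotection).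
Longest linear sequence: 8 steps (10 → 21, steps 6–13).

Steps most likely to fail:

1. Step 7 (dehydrogenation). Hydride abstraction by DDQ may occur at allylic C–H bonds of the side chain instead of at C4, or the electron-rich aryl silyl ether may be oxidised with loss of silicon, so that clean conversion to the chromene is not reached. The fallback builds the chromene ring by construction instead of by oxidation. It sets out from 1: MnO2 oxidation gives (2E,6E,10E)-geranylgeranial F1. Condensation of F1 with 2,3-dimethylhydroquinone (Cc1c(O)ccc(O)c1C; phenylboronic acid, AcOH, toluene, reflux; ortho-quinone methide formation and oxa-6π electrocyclisation) gives racemic 3,4-dehydro-γ-tocotrienol F2. Silylation as in step 6 gives the racemic triisopropylsilyl ether F3, and its enantiomers are separated by preparative HPLC on a chiral stationary phase. The (R)-enantiomer is 12, where the route is rejoined.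

2. Step 12 (key coupling). The alkenyllithium may be protonated before it reaches boron, iodine may add to other electron-rich alkenes, or part of the elimination may follow a syn course and erode the E geometry. The fallback makes the same C12′–C13′ bond by palladium catalysis and sets out from 15 and 7. Ramirez dibromo-olefination of 15 (CBr4, PPh3, Et3N, CH2Cl2, 0 °C) gives the 1,1-dibromoalkene F4. Iodide 7 is converted (t-BuLi, then ZnBr2) into the homoallylzinc bromide F5. Trans-selective Negishi mono-alkylation of F4 with F5 (cat. Pd(DPEphos)Cl2, THF) replaces the bromine trans to the chain and gives the (Z)-bromoalkene F6. Stereoretentive methylation of F6 (Me2Zn, cat. Pd(t-Bu3P)2) then comes back to the route at 20.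

3. Step 8 (terminal allylic oxidation). Oxidation may spread to allylic positions of the internal alkenes or run on to the enal, so that the terminal alcohol is obtained only at low conversion. The fallback moves the chain shortening to the chroman stage and sets out from 11. Bromohydrin formation at the terminal alkene (NBS, THF–H2O, 0 °C, selectivity from coiling of the chain in the aqueous medium) gives the bromohydrin F7. K2CO3 in MeOH closes it to the terminal epoxide F8. Periodic acid cleavage gives the chroman aldehyde F9. DDQ dehydrogenation of F9 as in step 7 comes back to the route at 15.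

**Further compounds**

F1 | step 7 | (2E,6E,10E)-geranylgeranial | CC(C)=CCC/C(C)=C/CC/C(C)=C/CC/C(C)=C/C=O
F2 | step 7 | racemic 3,4-dehydro-γ-tocotrienol | CC(C)=CCC/C(C)=C/CC/C(C)=C/CCC1(C)C=Cc2cc(O)c(C)c(C)c2O1
F3 | step 7 | racemic O-triisopropylsilyl-3,4-dehydro-γ-tocotrienol | CC(C)=CCC/C(C)=C/CC/C(C)=C/CCC1(C)C=Cc2cc(O[Si](C(C)C)(C(C)C)C(C)C)c(C)c(C)c2O1
F4 | step 12 | 1,1-dibromoalkene from aldehyde 15 | BrC(Br)=CCC/C(C)=C/CC/C(C)=C/CC[C@]1(C)C=Cc2cc(O[Si](C(C)C)(C(C)C)C(C)C)c(C)c(C)c2O1
F5 | step 12 | homoallylzinc bromide from iodide 7 | CC(C)=CCC/C(C)=C/CC/C(C)=C/CC/C(C)=C/CC/C(C)=C/CC[Zn]Br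
F6 | step 12 | (Z)-12′-bromoalkene, C13′ chain trans to C10′ | CC(C)=CCC/C(C)=C/CC/C(C)=C/CC/C(C)=C/CC/C(C)=C/CC/C(Br)=C/CC/C(C)=C/CC/C(C)=C/CC[C@]1(C)C=Cc2cc(O[Si](C(C)C)(C(C)C)C(C)C)c(C)c(C)c2O1
F7 | step 8 | terminal bromohydrin of 11 (11′-bromo-12′-ol, both epimers) | CC(C)(O)C(Br)CC/C(C)=C/CC/C(C)=C/CC[C@]1(C)CCc2cc(O[Si](C(C)C)(C(C)C)C(C)C)c(C)c(C)c2O1
F8 | step 8 | terminal 11′,12′-epoxide of 11 (both epimers) | CC1(C)OC1CC/C(C)=C/CC/C(C)=C/CC[C@]2(C)CCc3cc(O[Si](C(C)C)(C(C)C)C(C)C)c(C)c(C)c3O2
F9 | step 8 | (4E,8E)-4,8-dimethyl-11-[(2R)-2,7,8-trimethyl-6-(triisopropylsilyloxy)chroman-2-yl]undeca-4,8-dienal | O=CCC/C(C)=C/CC/C(C)=C/CC[C@]1(C)CCc2cc(O[Si](C(C)C)(C(C)C)C(C)C)c(C)c(C)c2O1
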